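The easy step comes first: J at the first reading over its time gives a starting rate s, which is 0.0600 M h⁻¹ in Monday's run and 0.0267 M h⁻¹ in Thursday's. Thursday's flask has Monday's L and a lower charge of Q, and its rate is about half of Monday's. So a = s/(Q charged) is taken as one value for both, within the scatter of a first reading.

| flask | Q | L | time |
|---|---|---|---|
| Monday's | 0.800 M | 0.960 M |  |
| Tuesday's | 0.400 M | 0.560 M |  |
| Saturday's | 0.800 M | 1.90 M |  |
| Thursday's | 0.400 M | 0.960 M |  |
| Friday's | 0.230 M | 0.960 M | 21 h |

- Monday's run (time / h: [J] / M): 0.75: 0.045; 2.3: 0.100; 4.4: 0.160; 6.9: 0.196; 9.9: 0.224; 13: 0.240; 17: 0.244; 21: 0.256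
- Tuesday's run (time / h: [J] / M): 0.75: 0.011; 2.3: 0.041; 4.4: 0.052; 6.9: 0.064; 9.9: 0.085; 13: 0.087; 17: 0.095; 21: 0.095
- Saturday's run (time / h: [J] / M): 0.75: 0.091; 2.3: 0.212; 4.4: 0.294; 6.9: 0.343; 9.9: 0.372; 13: 0.385; 17: 0.400; 21: 0.407
- Thursday's run (time / h: [J] / M): 0.75: 0.020; 2.3: 0.057; 4.4: 0.091; 6.9: 0.114; 9.9: 0.134; 13: 0.135; 17: 0.142; 21: 0.154

(each reading ± 0.004 M)

- Overall: Q + L -> J.
- Constant volume, constant temperature.
- What is held in complexes is read along with the free species.
- "The second partner" is L.
- An order is taken over about fifteen percent of the charge, up and down.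

- the power of [L] that the first rate follows, about the charge of the Monday's run; measure it at two percent of Q made into J
- the power of [Q] that the first rate follows, about the charge of the Monday's run; measure it at two percent of Q made into J (one fixed amount of J, the same in the runs compared)
- J in the Friday's run at 21 h, as a share of the Q charged

Monday's rate between the last readings is 0.00200 M h⁻¹, so, as read through the scatter, it has fallen by a factor of about 30.0. Mass action on the Q and L turned into J gives a factor of 0.499, which leaves a further slowing of about 15.0. If the whole slowing is written as one constant λ, the rate integrates in closed form: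

rate = s·exp(−λt), so J at the end = s/λ

P = (Q charged)/(J at the end) = λ/a

P is the inverse of the yield. The reckoning here sets the end at the 21 h reading. Monday's P is 3.12 and Thursday's is 2.60, so Monday's is higher, and between these two flasks, which share their charge of L, λ/a reads higher at the larger charge of Q. A straight line through these two points, which is an assumption of this reckoning, has a slope of 1.32 M⁻¹. At Friday's charge it gives P, the Q charged per J made, as:

2.37, a share of 42.2%

The forecast gives 1.05 for L, 1.05 for Q and 37% for Friday, holding that “the plateaus reflect a reversible equilibrium”. The share reckoned here stands above the forecast's.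

The flask gives 1.2 for L, 1.0 for Q and 40.4% for Friday.

    2 L ⇌ L2, settled at all times (17.90 M⁻¹)
    Q + L2 → J + L (0.2102 M⁻¹ h⁻¹)
    2 Q → Lx (0.07920 M⁻¹ h⁻¹)
    Q → Wy (0.09648 h⁻¹)

Friday's P is therefore 2.48, against the 2.37 reckoned from Monday and Thursday. The equations hold no step from J back to Q and L, and Q also leaves by steps that make no J. The turning of Q into Wy raises Friday's P. Friday's run without that step reaches 67.7% of the Q charged instead of 40.4%, which brings P down to 1.48.

(Readings and results come from a simulation from invented constants, and the scatter is random.)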